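In a one-step world, substrate and partner make product one for one, and I started from that world in deciding what to do with the cedar flask at 5.0 h. There, [partner] = 15.0 mM stood below [substrate] = 25 mM, so partner would be the limiting reagent and product would stop at 60.0%. I named this quantity, the charge of partner over the charge of substrate, the partner ceiling.

all flasks: substrate 25 mM; temperature 100 °C
- cedar: partner 15 mM; free catalyst 0.50 mM; the very flask that is asked about, followed so far
- alder: partner 15 mM; free catalyst 0.34 mM; run made earlier
- flask: partner 15.0 mM; free catalyst 0.50 mM; time 5.0 h

| run | time / min | product / % | substrate / % |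
|---|---|---|---|
| cedar | 50.0 | 59 | 39 |
| cedar | 90.0 | 60 | 40 |
| cedar | 150 | 60 | 41 |
| cedar | 180 | 57 | 42 |
| alder | 0.833 | 12 | 86 |
| alder | 2.00 | 27 | 73 |
| alder | 5.00 | 54 | 45 |
| alder | 10.0 | 60 | 42 |

(scatter of a reading: 1.5 percentage points)

- grey: change nothing and wait 1.5 h more
- amber: at 5.0 h add partner, 50.0% of the amount charged, then wait 1.5 h
- violet: at 5.0 h raise the temperature by 20 K, then wait 1.5 h
- green: at 5.0 h add free catalyst, 50.0% of the amount charged, then wait 1.5 h
- red: at 5.0 h take out 90% of the product then present, then wait 1.5 h

- product that was removed still counts
- the earlier runs were read with a standard deviation of 1.5 percentage points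
- additions bring no volume worth counting
- the earlier runs do not show what temperature does; that part of a forecast is a guess

- product, in percent of the substrate first charged, at 5.0 h
- which option adds most product ("none" when 2 percentage points or less is all one gets) (grey / amber / violet / green / red / none)
- product present, with what was taken out counted in, in percent of the substrate first charged, after green
- product present, with what was taken out counted in, in percent of the substrate first charged, after red

To test the ceiling, I replaced the cedar curve by its mean, 59.0%, with a standard error of 0.75 percentage points. The farthest reading, 57%, lay 2 points below that mean against a scatter of 1.5 points, so I read a flat line rather than a decline, 1 point under the ceiling. The alder flask, with 0.34 mM of free catalyst against 0.50 mM in cedar, read 60% at 10.0 min, which is the same height within the scatter.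

So I chose to leave the temperature, the catalyst and the product alone and to charge partner. Amber raises the ceiling by 30 points to 90.0%, and the 40.0% of substrate that the old ceiling leaves over covers that gain. For the time, I replaced the alder rise by its mean slope from the start to its third reading, 0.108 min⁻¹ as a fraction of the charge, which lay below the 0.135 min⁻¹ up to its second reading. That slope came from the alder flask, with 0.34 mM of free catalyst and with substrate read at 45% at that third reading, against 40.0% for amber to start on, so it was a rough estimate: it asked 2.78 min of the 1.5 h on offer. I assumed a catalyst still working at 5.0 h.

The forecast gave 60% (58% to 61.5%) now, amber as best, 60% (57.5% to 62%) after green and 60% (57.5% to 62.5%) after red, saying “More catalyst or heat has nothing to work on”.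

    catalyst intermediate C → by-product + catalyst intermediate D (k = 26.0 s⁻¹, Ea = 83.0 kJ mol⁻¹)
    catalyst intermediate B ⇌ catalyst intermediate C (K = 2.10, k = 0.440 s⁻¹, Ea = 86.0 kJ mol⁻¹, ΔH = −59.0 kJ mol⁻¹)
    partner + free catalyst → catalyst intermediate A (k = 67.0 L mol⁻¹ s⁻¹, Ea = 37.0 kJ mol⁻¹)
    substrate + catalyst intermediate A → catalyst intermediate B (k = 43.0 L mol⁻¹ s⁻¹, Ea = 52.0 kJ mol⁻¹)
    catalyst intermediate D ⇌ free catalyst + product (K = 0.150 M, k = 1.10 s⁻¹, Ea = 77.0 kJ mol⁻¹, ΔH = −65.0 kJ mol⁻¹)
    (constants at 100 °C)

The flask gave 59.8% at 5.0 h, and amber added 30 points, the gain the ceiling had promised, while green ended at 59.7% and red at 60.0%, so the forecast stood. A neighbour charged with 42 mM of substrate had a ceiling of 35.7% and gave 35.6%. The cedar flask had come to rest: it held 59.8% of product already at 30.0 min, with partner at 0% of its charge at 5.0 h. Left until 3000 min, it still held 59.8% of product, with substrate at 40.0%.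

All runs were generated by integration on assumed constants; the scatter is artificial.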